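The runs were generated by integration for substances that don't exist, noise included.

**One-step world.** Picture E + G giving Z and stopping there: the fraction of the E charged that is found as Z climbs and stays. The amber run does otherwise, falling from 42.7% at 0.500 h to 17.8% at 6.00 h. So Z is a stopover, and the books need more entries.

| flask | E | G | remark | time |
|---|---|---|---|---|
| amber | 0.050 M | 0.30 M | run made earlier |  |
| violet | 0.075 M | 0.30 M | run made earlier |  |
| grey | 0.10 M | 0.15 M | run made earlier |  |
| flask | 0.10 M | 0.300 M |  | 5.0 h |

| run | time / h | Z / % |
|---|---|---|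
| amber | 0.500 | 42.7 |
| amber | 0.667 | 33.8 |
| amber | 1.00 | 27.0 |
| amber | 1.50 | 21.3 |
| amber | 2.50 | 17.7 |
| amber | 4.00 | 17.9 |
| amber | 6.00 | 17.8 |
| violet | 0.833 | 32.4 |
| violet | 1.50 | 26.2 |
| violet | 2.50 | 23.3 |
| violet | 3.00 | 22.5 |
| violet | 4.00 | 22.1 |
| violet | 5.00 | 21.9 |
| violet | 6.00 | 21.3 |
| grey | 1.33 | 31.9 |
| grey | 2.50 | 23.8 |
| grey | 4.00 | 19.9 |
| grey | 5.00 | 17.7 |
| grey | 6.00 | 17.4 |

(standard deviation of a reading: 0.5 percentage points)

- the numbers in the tables scatter by 0.5 percentage points (one standard deviation)

- equivalents of G to E, everything else as given, that leave most Z at 5.0 h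
- the amount of Z then, in percent of the E charged
- the amount of Z with the amounts as given

**Open ledger.** Book E as the limiting reagent by charge: even the grey run holds more G than E. Enter Z late in each run. Grey, at 1.50 equivalents of G, shows 17.7% at 5.00 h. Violet, at 4.00, shows 21.9% at 5.00 h. Amber, at 6.00, shows 17.8% at 6.00 h. The rest of each charge stays unread, 78.1% in violet. The middle entry stands above both others, but the runs differ in E, in G or in both, so take a peak between them as a reading.

**Closing entry.** Take my own reckoning: let the Z fraction fall from a top value by a bend times the square of ln(equivalents/peak). The three entries give a bend of 0.104, a ratio of 3.01 and a top of 22.7%. That ratio is the peak equivalents, the G:E ratio where the late Z entry tops out; it is a reading with the scatter of the three entries, and it counts E and G by their ratio with the time held near 5.0 h. My reckoning puts the flask, at 3.00 equivalents, at 22.7%.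

**The forecast.** It puts the best ratio at 2.8 equiv, the Z there at 22.5% and the Z of the flask at 22.3%, slightly apart from my reckoning, on this ground: “The flask at 3 equiv therefore sits almost at the optimum.”

**Books closed.** The flask gives 22.3%, and its best is 22.3% at 3.02 equiv. At 5.00 h, E, Z, D, L and X in the flask sum to 100% of the charge. The flask's equivalents over the peak equivalents come to 0.997, so the cheap rule leaves the flask's charge where it stands, and the two computed amounts of Z print alike.

    2 E → X (k = 0.910 M⁻¹ min⁻¹)
    Z + G ⇌ Q + D (K = 1.30, k = 0.120 M⁻¹ min⁻¹)
    E + G ⇌ Q + Z (K = 4.50, k = 1.90 M⁻¹ min⁻¹)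
    D + G ⇌ Q + L (K = 0.140, k = 0.600 M⁻¹ min⁻¹)

**Second flask.** Charge 0.17 M of E, with G and the time as in the flask, which makes 1.76 equiv: the rule gives 19.8%. The computed neighbour gives less, 17.0%, with X at 49.4% of the charge.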